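## Analysis of the target

Compound 23 is a 3,4-dihydroisocoumarin: a benzene ring (ring A, C4a–C5–C6–C7–C8–C8a) fused to a six-membered lactone (ring B: C1, O2, C3, C4). Ring A carries only three contiguous substituents, the C8 hydroxyl, the carboxyl carbon C1 on C8a and the methylene C4 on C4a; C5, C6 and C7 are bare. The single stereocentre is C3, (R) by the sequence rule. It is at once the lactone alkoxy carbon, an allylic carbon of the (1E,3E)-heptadeca-1,3-dienyl chain and the neighbour of the benzylic C4 methylene. The C3–O2 bond is therefore the weak point: acid or zerovalent palladium can ionise it to a pentadienyl cation or a π-allyl complex, and base can eliminate across C3–C4. The (E,E)-diene has to be made geometrically pure, and the C8 phenol, hydrogen-bonded to C1=O, should not need a protecting group that is removed under such conditions. The difficulty is thus not complexity but the ordering of a few operations around one fragile centre. The strategy rests on the pattern of ring A, which is that of a 6-alkylsalicylate: C1, C8a, C8 and C7 form an acetoacetate unit and C6, C5 and C4a a 1,3-dielectrophile, so ring A can be built de novo with phenol and carboxyl already in place.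

## Retrosynthetic reasoning

The last bond made is the acyl–oxygen bond C1–O2 of ring B, which leads from 23 back to the open methyl ester 21, whose C3 oxygen is a silyl ether. Cutting here and not at C3–O2 makes the forward step an acyl substitution by the C3 oxygen. The bond between oxygen and the stereocentre is never formed or broken, and the dienylic lactone appears only after the last metal-catalysed step. The forward reaction has to remove the silyl group and close ring B without acid.

The diene of 21 is cut at the single bond between its two alkenes, giving terminal alkyne 15 and (E)-alkenyl iodide 18, itself one step from alkyne 16. This is preferred to an olefination because each alkene then comes from a syn hydrometalation of a terminal alkyne, the sp2–sp2 coupling retains both geometries, and the thirteen-carbon tail arrives in one piece. The coupling is placed before lactonisation on purpose: in 15 and 21 the allylic oxygen is a silyl ether, which zerovalent palladium cannot ionise.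

Alkyne 15 comes from 14 by removal of the C-silyl cap that protects the alkyne terminus through the earlier steps.

Ring A of 14 is cut at C6–C7 and C4a–C8a. This divides the ring into a four-carbon acetoacetate unit with its ester (C1, C8a, C8, C7), bis-silyl dienolate 12, and a three-carbon 1,3-dielectrophile (C6, C5, C4a), keto acetal 9, whose ketone carbon already carries the C4–C3 chain. No other pair of cuts delivers the C8 hydroxyl and the C1 ester from one cheap nucleophile, leaves the phenol unprotected and keeps the stereocentre outside the ring-forming events. The forward reaction must join the dienolate terminus to the acetal carbon before the ketone is touched, close the ring on the ketone and aromatise. It must do so under a Lewis acid that the propargylic silyl ether and the silylalkyne survive, which is why the chain is carried as an alkyne and not yet as the acid-labile dienyl carbinol.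

Dienolate 12 is traced to mono silyl enol ether 11 and then to keto ester 10 by two successive enol silylations.

In 9 the bond between the acetal carbon and its neighbouring methylene (C6–C5 of the future ring) is cut. This leads to orthoformate 7 as the one-carbon electrophile and to methyl ketone 6 through its kinetic enol silane 8. The cut is made here so that the stereocentre can be set beforehand on a simple substrate. A direct reagent-controlled aldol of a methyl ketone enolate with ynal 1 would be shorter, but such enolates discriminate poorly between the faces of so slim an aldehyde. The forward reaction has to enolise 6 on the methyl side only.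

Ketone 6 is the Wacker product of alkene 5, the silyl ether of homoallylic alcohol 4, and 4 is cut between the carbinol carbon and the allyl group into ynal 1 and allylborane 2. This step sets C3. Allylboration is among the most dependable reagent-controlled additions to aldehydes and both partners are commercial. The three allyl carbons become C4, C4a and C5, and 7 supplies C6.

## Alternatives that were turned down

Alternative 1: Ring A and the pyran ring are disconnected together, at C4a–C8a and C7–C8, back to the furan–yne A2, the propargyl ether of a chiral furyl carbinol. Forward, a gold catalyst would isomerise A2, the furan oxygen moving to C8, to the isochromanol A1.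
- For: two rings form in one catalytic, atom-economical step, C3 comes from a cheap three-carbon chiral building block, and the phenol again emerges free. On ring construction per step it is stronger than the chosen route.
- Against: A1 is an isochroman, so C1 must still be oxidised from CH2 to C=O next to an electron-rich phenol and in competition with the second benzylic position C4. The C3 substituent is only a silyloxymethyl group, so the chain needs deprotection, oxidation to an epimerisable α-alkoxy aldehyde and olefination chemistry whose E-selectivity is less secure than hydrometalation and coupling. A furan without a 5-substituent is also a less well-behaved partner in this isomerisation.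
- Comparison: the chosen strategy is longer before its key step, but it delivers C1 and C8 in their final oxidation states and never places C3 next to an enolisable carbonyl.

Alternative 2: Ring B is disconnected at C4a–C4 and C3–O2 into bromo acid A4 and triene A5. Forward, zerovalent palladium with a chiral phosphoramidite would insert into the C–Br bond, add the aryl group to the terminal alkene of A5 and let the carboxylate close onto the resulting π-allyl complex, giving the O-protected target A3 with C3 set by the ligand.
- For: it is clearly the strongest plan on step economy and convergence. Skeleton, lactone and stereocentre arise in a single catalytic step and only the methoxymethyl ether remains.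
- Against: the allyl unit is part of a pentadienyl system, so the carboxylate can attack at three positions and the remaining alkenes can lose their geometry through η3–η1 interconversion. Enantiocontrol of carboxylate attack on such an extended allyl is far less established than for stabilised carbon nucleophiles. A3 is itself a dienylic ester that the same catalyst can re-ionise, so regiochemistry and enantiomeric purity rest on kinetic control in a reversible manifold. The ether must then be removed with acid from exactly the compound that ionises most easily.
- Comparison: the chosen strategy cannot match the brevity. In its place it sets C3 by a reagent-controlled addition of predictable sense, never exposes the dienylic C–O bond to zerovalent palladium or acid, and needs no phenol protecting group.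

Alternative 3: Ring A is disconnected at C8–C8a and C4a–C5 into methoxydiene A7 and alkynoate A8, which already holds the silylated carbinol and the complete dienyl chain. Forward, A7 and A8 would combine on heating in a Diels–Alder reaction and the bicyclic adduct would extrude its two-carbon bridge (Alder–Rickert) to give methyl ether A6.
- For: on regiochemistry it is at least as strong as the chosen plan. The donor-substituted diene terminus and the acceptor-substituted alkyne carbon pair unambiguously, there is no second electrophilic site and no Lewis acid.
- Against: cycloaddition to a β-alkyl alkynoate and the retro-Diels–Alder step need prolonged heating well above 150 °C. A8 contains an (E,E)-diene that is itself a Diels–Alder partner for the alkynoate of a second molecule and is open to thermal E/Z isomerisation and hydrogen shifts. A6 is an aryl methyl ether whose cleavage needs boron or aluminium halides, which would ionise the dienylic silyl ether or the later lactone. A8 also demands that the diene be built early and carried through.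
- Comparison: the chosen strategy forms the same ring at low temperature, delivers the phenol free and postpones the diene until ring A exists. Its price is the Lewis acid, so the thermal cycloaddition is kept in reserve for a chain that does not yet contain the diene.

Key step: step 7

Remark on the chemistry: enol ethers 11 and 12 are taken as E/Z mixtures at their enol double bonds; no geometry is drawn because both carbons end in ring A.
Remark on the chemistry: reagent 2 is the allylborane of the (−)-α-pinene series, taken to deliver allyl to the Re face of 1 as it does with other unhindered aldehydes.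

## Route

Step 1
Reactants: 1 3-(trimethylsilyl)prop-2-ynal; 2 (+)-B-allyldiisopinocampheylborane
Product: 4 (3R)-1-(trimethylsilyl)hex-5-en-1-yn-3-ol, via borinate ester 3 (not isolated)
Conditions: 2 (1.2 equiv), Et2O, −78 °C; then pH 7 buffer, MeOH, 30% H2O2, 0 °C to rt
Reagents that add atoms: none
Why: Brown allylboration through a closed chair transition state with the slim alkynyl group equatorial; reagent 2 delivers allyl to the Re face of 1, which gives the (R)-carbinol because the alkynyl group outranks the new CH2. Buffered peroxide cleaves borinate 3 without touching the C-silyl group.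

Step 2
Reactants: 4 (3R)-1-(trimethylsilyl)hex-5-en-1-yn-3-ol
Product: 5 tert-butyldimethyl{[(3R)-1-(trimethylsilyl)hex-5-en-1-yn-3-yl]oxy}silane
Conditions: tBuMe2SiCl, imidazole, DMF, rt
Reagents that add atoms: tert-butyldimethylsilyl chloride, CC(C)(C)[Si](C)(C)Cl
Why: Standard silylation of a secondary propargylic alcohol; the tert-butyldimethylsilyl ether is chosen to survive the Lewis acid of step 7 and to fall to fluoride at the end.

Step 3
Reactants: 5 tert-butyldimethyl{[(3R)-1-(trimethylsilyl)hex-5-en-1-yn-3-yl]oxy}silane
Product: 6 (4R)-4-[(tert-butyldimethylsilyl)oxy]-6-(trimethylsilyl)hex-5-yn-2-one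
Conditions: PdCl2 (10 mol%), p-benzoquinone (1.2 equiv), DMF/H2O (7:1), rt
Reagents that add atoms: water, O
Why: Wacker oxidation: Markovnikov hydroxypalladation of the monosubstituted alkene by divalent palladium and β-hydride elimination give the methyl ketone, benzoquinone returning zerovalent palladium to the divalent state. The copper-free, near-neutral medium is chosen to spare the silylalkyne and the silyl ether, and the carbinol centre is not enolisable.

Step 4
Reactants: 6 (4R)-4-[(tert-butyldimethylsilyl)oxy]-6-(trimethylsilyl)hex-5-yn-2-one; 7 trimethyl orthoformate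
Product: 9 (5R)-5-[(tert-butyldimethylsilyl)oxy]-1,1-dimethoxy-7-(trimethylsilyl)hept-6-yn-3-one, via kinetic silyl enol ether 8 (not isolated)
Conditions: LiN(iPr)2 (LDA), THF, −78 °C, then Me3SiCl; solvent exchange to CH2Cl2; 7 (3 equiv), Me3SiOTf (10 mol%), −78 °C; Et3N, aq NaHCO3
Reagents that add atoms: none
Why: LiN(iPr)2 deprotonates the methyl group, the less hindered α-position, and silylation fixes the terminal enol ether 8; Me3SiOTf ionises 7 to the dimethoxycarbenium ion, which 8 captures in a Mukaiyama-type addition to give the β-keto acetal. Low temperature and the absence of free base after silylation guard against β-elimination of the silyloxy group.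

Step 5
Reactants: 10 methyl acetoacetate
Product: 11 methyl 3-[(trimethylsilyl)oxy]but-2-enoate
Conditions: Me3SiCl, Et3N, hexane, rt
Reagents that add atoms: chlorotrimethylsilane, C[Si](C)(C)Cl
Why: O-Silylation of the enol of a β-keto ester under soft enolisation, the standard access to the mono silyl enol ether.

Step 6
Reactants: 11 methyl 3-[(trimethylsilyl)oxy]but-2-enoate
Product: 12 1-methoxy-1,3-bis[(trimethylsilyl)oxy]buta-1,3-diene
Conditions: LiN(iPr)2 (LDA), THF, −78 °C; Me3SiCl, −78 °C to rt
Reagents that add atoms: chlorotrimethylsilane, C[Si](C)(C)Cl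
Why: Deprotonation of the vinylogous methyl group of 11 and O-silylation of the dienolate give the bis-silyl dienolate, the synthetic equivalent of the acetoacetate dianion. It is moisture-sensitive and is used directly.

Step 7
Reactants: 9 (5R)-5-[(tert-butyldimethylsilyl)oxy]-1,1-dimethoxy-7-(trimethylsilyl)hept-6-yn-3-one; 12 1-methoxy-1,3-bis[(trimethylsilyl)oxy]buta-1,3-diene
Product: 14 methyl 2-{(2R)-2-[(tert-butyldimethylsilyl)oxy]-4-(trimethylsilyl)but-3-yn-1-yl}-6-hydroxybenzoate, via open-chain keto ester 13 (not isolated)
Conditions: 12 (1.5 equiv), TiCl4 (1.1 equiv), CH2Cl2, −78 °C to 0 °C; aq NaHCO3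
Reagents that add atoms: none
Why: This is the formal [3+3] cyclocondensation of a 1,3-bis(silyloxy)diene with a β-keto acetal, a known route to 6-substituted salicylates: TiCl4 ionises the dimethyl acetal of 9 to an oxocarbenium ion, which the terminal carbon of 12 attacks in a Mukaiyama-type addition to give the open-chain adduct 13 (bond C6–C7). The titanium enolate of the resulting β-keto ester then adds through its central carbon to the titanium-activated ketone in a 6-(enolendo)-exo-trig aldol closure (bond C4a–C8a), and loss of water and of the second methanol aromatises ring A, the only ring closed, so that the phenol emerges free and next to the ester. No stereocentre is created that survives, since the methoxy-bearing carbon of 13 and the aldol carbinol are both flattened, and the (R)-carbinol is a spectator whose C–O bond is never broken. The regioselectivity needed is attack of the diene terminus on the acetal carbon before the ketone; it is secured by the much higher electrophilicity of the oxocarbenium ion, and the same connectivity results if the acetal first collapses to the 3-methoxy enone, because conjugate addition occurs at the same carbon. The chemoselectivity needed is survival of the propargylic silyl ether and of the C-silyl alkyne. Low temperature, the poor donor ability of a bulky propargylic silyl ether oxygen and the excess of the highly nucleophilic diene are expected to provide it.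

Step 8
Reactants: 14 methyl 2-{(2R)-2-[(tert-butyldimethylsilyl)oxy]-4-(trimethylsilyl)but-3-yn-1-yl}-6-hydroxybenzoate
Product: 15 methyl 2-{(2R)-2-[(tert-butyldimethylsilyl)oxy]but-3-yn-1-yl}-6-hydroxybenzoate
Conditions: K2CO3, MeOH, rt; aq NH4Cl
Reagents that add atoms: none
Why: Methoxide-induced protodesilylation of the alkynylsilane; the secondary silyl ether is stable and transesterification of the methyl ester is degenerate.

Step 9
Reactants: 16 pentadec-1-yne
Product: 18 (1E)-1-iodopentadec-1-ene, via alkenylzirconocene chloride 17 (not isolated)
Conditions: Cp2Zr(H)Cl, THF, rt; then I2, 0 °C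
Reagents that add atoms: iodine, II
Why: Syn hydrozirconation places zirconium on the terminal carbon, and iodinolysis of the C–Zr bond proceeds with retention to the (E)-iodide.

Step 10
Reactants: 15 methyl 2-{(2R)-2-[(tert-butyldimethylsilyl)oxy]but-3-yn-1-yl}-6-hydroxybenzoate; 18 (1E)-1-iodopentadec-1-ene
Product: 21 methyl 2-{(2R,3E,5E)-2-[(tert-butyldimethylsilyl)oxy]nonadeca-3,5-dien-1-yl}-6-hydroxybenzoate, via dizirconated alkenyl species 19 (not isolated), via alkenylzinc chloride 20 (not isolated)
Conditions: Cp2Zr(H)Cl (2.2 equiv), THF, 0 °C to rt; ZnCl2 (1.2 equiv); 18 (1.1 equiv), Pd(PPh3)4 (5 mol%), THF, rt; aq NH4Cl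
Reagents that add atoms: none
Why: Hydrozirconation–Negishi coupling: the first equivalent of Cp2Zr(H)Cl is consumed by the phenol (zirconium aryloxide and H2), the second adds syn and terminally to the alkyne to give 19, ZnCl2 relays the alkenyl group to zinc (20), and zerovalent palladium couples it with 18 with retention at both alkenes. The carbinol is still a silyl ether, which zerovalent palladium cannot ionise, and no bond to the stereocentre is touched.

Step 11
Reactants: 21 methyl 2-{(2R,3E,5E)-2-[(tert-butyldimethylsilyl)oxy]nonadeca-3,5-dien-1-yl}-6-hydroxybenzoate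
Product: 23 (3R)-3-[(1E,3E)-heptadeca-1,3-dien-1-yl]-8-hydroxy-3,4-dihydro-1H-isochromen-1-one, via hydroxy ester 22 (not isolated)
Conditions: Bu4NF (2.5 equiv), THF, 0 °C to rt; aq NH4Cl
Reagents that add atoms: none
Why: Fluoride cleaves the silyl ether, and the freed C3 oxygen of 22, held next to the ester, closes ring B by 6-exo-trig acyl substitution with loss of methoxide (lactonisation by transesterification). The C3–O bond is not broken, so the (R) configuration is kept, and neither acid nor palladium meets the dienylic lactone.

## Compound list

1 | 3-(trimethylsilyl)prop-2-ynal | C[Si](C)(C)C#CC=O | starting material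
2 | (+)-B-allyldiisopinocampheylborane, allylbis[(1S,2R,3S,5S)-2,6,6-trimethylbicyclo[3.1.1]heptan-3-yl]borane, the (−)-α-pinene series | C=CCB([C@H]1C[C@H]2C[C@@H]([C@@H]1C)C2(C)C)[C@H]1C[C@H]2C[C@@H]([C@@H]1C)C2(C)C | starting material
3 | (3R)-1-(trimethylsilyl)hex-5-en-1-yn-3-yl diisopinocampheylborinate | C[Si](C)(C)C#C[C@H](OB([C@H]1C[C@H]2C[C@@H]([C@@H]1C)C2(C)C)[C@H]1C[C@H]2C[C@@H]([C@@H]1C)C2(C)C)CC=C | intermediate
4 | (3R)-1-(trimethylsilyl)hex-5-en-1-yn-3-ol | C[Si](C)(C)C#C[C@H](O)CC=C | intermediate
5 | tert-butyldimethyl{[(3R)-1-(trimethylsilyl)hex-5-en-1-yn-3-yl]oxy}silane | C[Si](C)(C)C#C[C@H](O[Si](C)(C)C(C)(C)C)CC=C | intermediate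
6 | (4R)-4-[(tert-butyldimethylsilyl)oxy]-6-(trimethylsilyl)hex-5-yn-2-one | C[Si](C)(C)C#C[C@H](O[Si](C)(C)C(C)(C)C)CC(C)=O | intermediate
7 | trimethyl orthoformate | COC(OC)OC | starting material
8 | tert-butyldimethyl{[(3R)-1-(trimethylsilyl)-5-[(trimethylsilyl)oxy]hex-5-en-1-yn-3-yl]oxy}silane | C[Si](C)(C)C#C[C@H](O[Si](C)(C)C(C)(C)C)CC(=C)O[Si](C)(C)C | intermediate
9 | (5R)-5-[(tert-butyldimethylsilyl)oxy]-1,1-dimethoxy-7-(trimethylsilyl)hept-6-yn-3-one | C[Si](C)(C)C#C[C@H](O[Si](C)(C)C(C)(C)C)CC(=O)CC(OC)OC | intermediate
10 | methyl acetoacetate | COC(=O)CC(C)=O | starting material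
11 | methyl 3-[(trimethylsilyl)oxy]but-2-enoate (E/Z mixture) | COC(=O)C=C(C)O[Si](C)(C)C | intermediate
12 | 1-methoxy-1,3-bis[(trimethylsilyl)oxy]buta-1,3-diene (E/Z mixture) | COC(O[Si](C)(C)C)=CC(=C)O[Si](C)(C)C | intermediate
13 | methyl (9R)-9-[(tert-butyldimethylsilyl)oxy]-5-methoxy-3,7-dioxo-11-(trimethylsilyl)undec-10-ynoate (both C5 epimers, as titanium enolate) | COC(=O)CC(=O)CC(OC)CC(=O)C[C@@H](O[Si](C)(C)C(C)(C)C)C#C[Si](C)(C)C | intermediate
14 | methyl 2-{(2R)-2-[(tert-butyldimethylsilyl)oxy]-4-(trimethylsilyl)but-3-yn-1-yl}-6-hydroxybenzoate | C[Si](C)(C)C#C[C@H](O[Si](C)(C)C(C)(C)C)Cc1cccc(O)c1C(=O)OC | intermediate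
15 | methyl 2-{(2R)-2-[(tert-butyldimethylsilyl)oxy]but-3-yn-1-yl}-6-hydroxybenzoate | C#C[C@H](O[Si](C)(C)C(C)(C)C)Cc1cccc(O)c1C(=O)OC | intermediate
16 | pentadec-1-yne | CCCCCCCCCCCCCC#C | starting material
17 | chlorobis(cyclopentadienyl)[(1E)-pentadec-1-en-1-yl]zirconium | CCCCCCCCCCCCC/C=C/[Zr](Cl)(C1C=CC=C1)C1C=CC=C1 | intermediate
18 | (1E)-1-iodopentadec-1-ene | CCCCCCCCCCCCC/C=C/I | intermediate
19 | methyl 2-{(2R,3E)-2-[(tert-butyldimethylsilyl)oxy]-4-[chlorobis(cyclopentadienyl)zirconio]but-3-en-1-yl}-6-{[chlorobis(cyclopentadienyl)zirconio]oxy}benzoate | COC(=O)c1c(O[Zr](Cl)(C2C=CC=C2)C2C=CC=C2)cccc1C[C@@H](O[Si](C)(C)C(C)(C)C)/C=C/[Zr](Cl)(C1C=CC=C1)C1C=CC=C1 | intermediate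
20 | chloro{(1E,3R)-3-[(tert-butyldimethylsilyl)oxy]-4-[2-(methoxycarbonyl)-3-{[chlorobis(cyclopentadienyl)zirconio]oxy}phenyl]but-1-en-1-yl}zinc | COC(=O)c1c(O[Zr](Cl)(C2C=CC=C2)C2C=CC=C2)cccc1C[C@@H](O[Si](C)(C)C(C)(C)C)/C=C/[Zn]Cl | intermediate
21 | methyl 2-{(2R,3E,5E)-2-[(tert-butyldimethylsilyl)oxy]nonadeca-3,5-dien-1-yl}-6-hydroxybenzoate | CCCCCCCCCCCCC/C=C/C=C/[C@H](O[Si](C)(C)C(C)(C)C)Cc1cccc(O)c1C(=O)OC | intermediate
22 | methyl 2-hydroxy-6-[(2R,3E,5E)-2-hydroxynonadeca-3,5-dien-1-yl]benzoate | CCCCCCCCCCCCC/C=C/C=C/[C@H](O)Cc1cccc(O)c1C(=O)OC | intermediate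
23 | (3R)-3-[(1E,3E)-heptadeca-1,3-dien-1-yl]-8-hydroxy-3,4-dihydro-1H-isochromen-1-one | CCCCCCCCCCCCC/C=C/C=C/[C@H]1Cc2cccc(O)c2C(=O)O1 | target

## Step count and least certain steps

Total step count: 11. Longest linear sequence: 8 steps (steps 1, 2, 3, 4, 7, 8, 10, 11).

**Step 7 (key step).** The most likely failure is that the ionised acetal is captured inside the molecule by the silyl ether oxygen, giving a six-membered cyclic ether with loss of the silyl group, or that TiCl4 desilylates or β-eliminates the silyloxy group before 12 intervenes. Hydrolytic decay of 12 and incomplete aromatisation are lesser concerns. The fallback drops the Lewis acid and builds ring A thermally from the same chiral material, setting out from alkene 5.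
- Lemieux–Johnson cleavage (OsO4 cat., NaIO4, 2,6-lutidine, dioxane/H2O) would give the aldehyde (3R)-3-[(tert-butyldimethylsilyl)oxy]-5-(trimethylsilyl)pent-4-ynal F1.
- Corey–Fuchs olefination (CBr4, PPh3, CH2Cl2, 0 °C) would give the dibromoalkene tert-butyl{[(3R)-6,6-dibromo-1-(trimethylsilyl)hex-5-en-1-yn-3-yl]oxy}dimethylsilane F2.
- n-BuLi (2 equiv, THF, −78 °C) followed by methyl chloroformate would give the ynoate methyl (5R)-5-[(tert-butyldimethylsilyl)oxy]-7-(trimethylsilyl)hepta-2,6-diynoate F3.
- Heating F3 with 1-(trimethylsilyloxy)cyclohexa-1,3-diene (toluene, sealed tube, about 170 °C) should give the bicyclo[2.2.2]octadiene cycloadduct F4, which loses ethene in the same operation (Alder–Rickert) to the aryl silyl ether methyl 2-{(2R)-2-[(tert-butyldimethylsilyl)oxy]-4-(trimethylsilyl)but-3-yn-1-yl}-6-[(trimethylsilyl)oxy]benzoate F5.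
- Methanolic work-up frees the phenol and the route is rejoined at 14.

The weakness of this cycloaddition with a dienyl chain does not apply here, because the chain is still a silylalkyne.

**Step 10.** The zirconium hydride can be consumed by the phenol faster than planned or can reduce the ester, and transmetalation of the branched alkenyl group may be slow enough for protodemetalation to compete. The fallback replaces zirconium and zinc by tin and sets out from 15. Hydrostannation (Bu3SnH, PdCl2(PPh3)2 cat., THF, 0 °C), which tolerates the phenol, would give the (E)-alkenylstannane methyl 2-{(2R,3E)-2-[(tert-butyldimethylsilyl)oxy]-4-(tributylstannyl)but-3-en-1-yl}-6-hydroxybenzoate F6. Stille coupling with 18 (Pd2(dba)3, AsPh3, CuI, DMF, rt) returns to 21.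

**Step 11.** Ring closure may stall at hydroxy ester 22 because the phenoxide formed under basic fluoride deactivates the ester, or the basic medium may eliminate across C3–C4 of the product. The fallback closes ring B before the diene exists, when acid is harmless, and makes the last C–C bond without zerovalent palladium. It sets out from 15.
- Bu4NF (THF) would give methyl 2-hydroxy-6-[(2R)-2-hydroxybut-3-yn-1-yl]benzoate F7.
- TsOH·H2O (cat., CH2Cl2) would close it to (3R)-3-ethynyl-8-hydroxy-3,4-dihydro-1H-isochromen-1-one F8.
- Hydrostannation (Bu3SnH, PdCl2(PPh3)2 cat., THF, 0 °C) would give (3R)-8-hydroxy-3-[(E)-2-(tributylstannyl)ethenyl]-3,4-dihydro-1H-isochromen-1-one F9.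
- Coupling of F9 with 18 mediated by copper thiophene-2-carboxylate (CuTC, monovalent copper, NMP, rt) returns to 23.

**Step 3.** Divalent palladium may engage the alkyne of this 1,5-enyne, or the homoallylic oxygen may steer the oxidation toward the aldehyde. The fallback hydrates the alkene by a radical path and sets out from 5. Mukaiyama hydration (Co(acac)2 cat., PhSiH3, O2, THF/iPrOH, rt) would give (2RS,4R)-4-[(tert-butyldimethylsilyl)oxy]-6-(trimethylsilyl)hex-5-yn-2-ol F10. Oxidation with the periodinane DMP (NaHCO3, CH2Cl2) returns to 6.

**Step 1.** Facial discrimination may fall short with so slim an aldehyde, and the C-silyl group may be lost during the oxidative work-up. The fallback sets the centre by reduction instead of C–C bond formation and sets out from 4 of insufficient enantiomeric purity. MnO2 (CH2Cl2, rt) would give 1-(trimethylsilyl)hex-5-en-1-yn-3-one F11. Base-free asymmetric transfer hydrogenation with the amido complex prepared from RuCl[(R,R)-TsDPEN](p-cymene) in iPrOH (rt) returns to 4; the alkynyl group takes the place of the aryl group of the usual model, which leads to the (R)-carbinol.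

## Further compounds

F1 | step 7 | (3R)-3-[(tert-butyldimethylsilyl)oxy]-5-(trimethylsilyl)pent-4-ynal | C[Si](C)(C)C#C[C@H](O[Si](C)(C)C(C)(C)C)CC=O
F2 | step 7 | tert-butyl{[(3R)-6,6-dibromo-1-(trimethylsilyl)hex-5-en-1-yn-3-yl]oxy}dimethylsilane | C[Si](C)(C)C#C[C@H](O[Si](C)(C)C(C)(C)C)CC=C(Br)Br
F3 | step 7 | methyl (5R)-5-[(tert-butyldimethylsilyl)oxy]-7-(trimethylsilyl)hepta-2,6-diynoate | C[Si](C)(C)C#C[C@H](O[Si](C)(C)C(C)(C)C)CC#CC(=O)OC
F4 | step 7 | methyl 3-{(2R)-2-[(tert-butyldimethylsilyl)oxy]-4-(trimethylsilyl)but-3-yn-1-yl}-1-[(trimethylsilyl)oxy]bicyclo[2.2.2]octa-2,5-diene-2-carboxylate (bridgehead diastereomers) | COC(=O)C1=C(C[C@@H](O[Si](C)(C)C(C)(C)C)C#C[Si](C)(C)C)C2C=CC1(O[Si](C)(C)C)CC2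
F5 | step 7 | methyl 2-{(2R)-2-[(tert-butyldimethylsilyl)oxy]-4-(trimethylsilyl)but-3-yn-1-yl}-6-[(trimethylsilyl)oxy]benzoate | C[Si](C)(C)C#C[C@H](O[Si](C)(C)C(C)(C)C)Cc1cccc(O[Si](C)(C)C)c1C(=O)OC
F6 | step 10 | methyl 2-{(2R,3E)-2-[(tert-butyldimethylsilyl)oxy]-4-(tributylstannyl)but-3-en-1-yl}-6-hydroxybenzoate | CCCC[Sn](CCCC)(CCCC)/C=C/[C@H](O[Si](C)(C)C(C)(C)C)Cc1cccc(O)c1C(=O)OC
F7 | step 11 | methyl 2-hydroxy-6-[(2R)-2-hydroxybut-3-yn-1-yl]benzoate | C#C[C@H](O)Cc1cccc(O)c1C(=O)OC
F8 | step 11 | (3R)-3-ethynyl-8-hydroxy-3,4-dihydro-1H-isochromen-1-one | C#C[C@H]1Cc2cccc(O)c2C(=O)O1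
F9 | step 11 | (3R)-8-hydroxy-3-[(E)-2-(tributylstannyl)ethenyl]-3,4-dihydro-1H-isochromen-1-one | CCCC[Sn](CCCC)(CCCC)/C=C/[C@H]1Cc2cccc(O)c2C(=O)O1
F10 | step 3 | (2RS,4R)-4-[(tert-butyldimethylsilyl)oxy]-6-(trimethylsilyl)hex-5-yn-2-ol | C[Si](C)(C)C#C[C@H](O[Si](C)(C)C(C)(C)C)CC(C)O
F11 | step 1 | 1-(trimethylsilyl)hex-5-en-1-yn-3-one | C[Si](C)(C)C#CC(=O)CC=C
A1 | alternative 1 | (3R)-3-{[(tert-butyldiphenylsilyl)oxy]methyl}-3,4-dihydro-1H-isochromen-8-ol | CC(C)(C)[Si](c1ccccc1)(c1ccccc1)OC[C@H]1Cc2cccc(O)c2CO1
A2 | alternative 1 | tert-butyl{[(2R)-3-(furan-2-yl)-2-(prop-2-yn-1-yloxy)propyl]oxy}diphenylsilane | CC(C)(C)[Si](c1ccccc1)(c1ccccc1)OC[C@H](OCC#C)Cc1ccco1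
A3 | alternative 2 | (3R)-3-[(1E,3E)-heptadeca-1,3-dien-1-yl]-8-(methoxymethoxy)-3,4-dihydro-1H-isochromen-1-one | CCCCCCCCCCCCC/C=C/C=C/[C@H]1Cc2cccc(OCOC)c2C(=O)O1
A4 | alternative 2 | 2-bromo-6-(methoxymethoxy)benzoic acid | COCOc1cccc(Br)c1C(=O)O
A5 | alternative 2 | (3E,5E)-nonadeca-1,3,5-triene | C=C/C=C/C=C/CCCCCCCCCCCCC
A6 | alternative 3 | methyl 2-{(2R,3E,5E)-2-[(tert-butyldimethylsilyl)oxy]nonadeca-3,5-dien-1-yl}-6-methoxybenzoate | CCCCCCCCCCCCC/C=C/C=C/[C@H](O[Si](C)(C)C(C)(C)C)Cc1cccc(OC)c1C(=O)OC
A7 | alternative 3 | 1-methoxycyclohexa-1,3-diene | COC1=CC=CCC1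
A8 | alternative 3 | methyl (5R,6E,8E)-5-[(tert-butyldimethylsilyl)oxy]docosa-6,8-dien-2-ynoate | CCCCCCCCCCCCC/C=C/C=C/[C@H](O[Si](C)(C)C(C)(C)C)CC#CC(=O)OC
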